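The route rests on breaking the piperidine ring at C5'–C6'. C6' is the methylene carbon of an N-methylglycine unit. C4' sits next to the arene carbon that later becomes C8 of the chromone. An α-amino radical made by loss of CO2 can therefore close onto a 1-arylvinyl group. One photoredox operation forms the C5'–C6' bond, closes the piperidine 6-endo, and sets C4' by hydrogen-atom transfer anti to the C3' silyloxy group. The precursor is an open-chain (S)-allylic silyl ether. It carries the 2,4,6-trimethoxyphenyl ring on the inner alkene carbon and the free amino acid on nitrogen. The pyranone ring and the angelate follow by established chemistry.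

Key step: step 6

Remark: primed locants number the piperidine (N1', oxygen on C3', arene on C4'); the target SMILES decodes as (3'S,4'R), cis, with a (Z)-2-methylbut-2-enoate, and every structure below follows that reading.

Step 1
Reactants: 1 sarcosine tert-butyl ester hydrochloride; 2 2-chloro-N-methoxy-N-methylacetamide
Product: 3 tert-butyl N-{2-[methoxy(methyl)amino]-2-oxoethyl}-N-methylglycinate
Conditions: K2CO3 (3 equiv), NaI (10 mol %), MeCN, 50 °C
Reagents that add atoms: none
Why: Iodide-assisted SN2 N-alkylation of a secondary amine by an α-chloroamide is routine, and the product nitrogen, flanked by two acylmethyl arms, is too poor a nucleophile to quaternise.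

Step 2
Reactants: 4 2',4',6'-trimethoxyacetophenone
Product: 5 N'-[1-(2,4,6-trimethoxyphenyl)ethylidene]-2,4,6-triisopropylbenzenesulfonohydrazide
Conditions: 2,4,6-triisopropylbenzenesulfonohydrazide (1.1 equiv), conc. HCl (cat.), MeCN, 25–40 °C, extended time
Reagents that add atoms: 2,4,6-triisopropylbenzenesulfonohydrazide, CC(C)c1cc(C(C)C)c(S(=O)(=O)NN)c(C(C)C)c1
Why: Acid-catalysed hydrazone condensation prepares the Shapiro reaction; the triisopropylphenylsulfonyl group has no ortho hydrogen that could be lithiated and fragments at 0 °C, and the hindered ketone only needs time.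

Step 3
Reactants: 5 the sulfonylhydrazone; 3 the Weinreb amide tert-butyl ester
Product: 7 tert-butyl N-methyl-N-[2-oxo-3-(2,4,6-trimethoxyphenyl)but-3-en-1-yl]glycinate, via 1-arylvinyllithium 6 (not isolated)
Conditions: 5, n-BuLi (2.1 equiv), THF, −78 °C, then 0 °C until N2 evolution stops; −78 °C, 3 (0.8 equiv); inverse quench into cold aq. NH4Cl
Reagents that add atoms: n-butyllithium, [Li]CCCC (supplies the lithium of 6 only)
Why: Shapiro reaction followed by Weinreb ketone synthesis: deprotonation at N–H and then at the only α-C–H set, with loss of sulfinate and N2, gives the methoxy-chelated vinyllithium 6, which adds once to the chelating amide faster than to the tert-butyl ester, and the adduct collapses to the enone only in the cold quench, where the released hydroxylamine has little chance to add back.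

Step 4
Reactants: 7 the amino enone
Product: 8 tert-butyl N-[(2S)-2-hydroxy-3-(2,4,6-trimethoxyphenyl)but-3-en-1-yl]-N-methylglycinate
Conditions: (S)-1-methyl-3,3-diphenyltetrahydro-1H,3H-pyrrolo[1,2-c][1,3,2]oxazaborole ((S)-Me-CBS, 0.3 equiv), catecholborane (2 equiv), toluene, −78 °C; MeOH, then aq. NaOH wash
Reagents that add atoms: none
Why: In this Corey–Bakshi–Shibata reduction the ketone binds through the lone pair beside the smaller CH2N arm and turns the α-branched 1-arylvinyl group away from the catalyst, so the (S)-catalyst should give the (S)-carbinol (S because CH2N outranks the vinyl carbon), while catecholborane at −78 °C avoids hydroboration and 1,4-reduction and the doubly acylmethylated nitrogen is only a weak Lewis base.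

Step 5
Reactants: 8 the (S)-allylic alcohol
Product: 11 N-[(2S)-2-(tert-butyldimethylsilyloxy)-3-(2,4,6-trimethoxyphenyl)but-3-en-1-yl]-N-methylglycine, via silyl ether tert-butyl ester 9 (not isolated), via silyl ether silyl ester 10 (not isolated)
Conditions: TBSOTf (3.5 equiv), 2,6-lutidine (5 equiv), CH2Cl2, 0 °C to 25 °C; then K2CO3, THF/MeOH/H2O, 25 °C; pH 6 phosphate buffer, extraction
Reagents that add atoms: tert-butyldimethylsilyl trifluoromethanesulfonate, CC(C)(C)[Si](C)(C)OS(=O)(=O)C(F)(F)F
Why: Silyl triflate/lutidine silylates the carbinol and, in excess, turns the tert-butyl ester into the silyl ester with loss of isobutene (a known non-protic tert-butyl ester cleavage), so no Brønsted acid meets the acid-sensitive electron-rich styrene, mild carbonate hydrolysis frees only the labile silyl ester, the silyl ether prevents lactonisation to a morpholinone, and C3' is untouched.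

Step 6
Reactants: 11 the (S)-amino acid
Product: 12 (3S,4R)-3-(tert-butyldimethylsilyloxy)-1-methyl-4-(2,4,6-trimethoxyphenyl)piperidine
Conditions: [Ir(dF(CF3)ppy)2(dtbbpy)]PF6 (1 mol %), 2,4,6-triisopropylbenzenethiol (10 mol %), K2HPO4 (1.2 equiv), degassed DMF (0.01 M), 450 nm LEDs, 25 °C
Reagents that add atoms: none
Why: The excited trivalent iridium complex removes one electron from the amino carboxylate of 11, CO2 is lost, the nucleophilic N–CH2 radical (C6') adds to the unsubstituted alkene terminus C5', the C4' benzylic radical takes hydrogen from the arenethiol, and the thiyl radical is reduced by the divalent iridium complex and reprotonated, so the step is redox-neutral with thiol and base regenerated. The closest known reaction type is the photoredox decarboxylative hydroaminoalkylation of styrenes by α-amino acids with a thiol hydrogen-atom-transfer cocatalyst, run here within one molecule. The piperidine closes 6-endo-trig, because the bulky aryl group on the inner carbon C4' blocks the 5-exo path and only the endo path leads to a tertiary benzylic radical. C3' is carried through unchanged and C4' is set in the hydrogen transfer: A(1,3)-type strain with the two ortho-methoxy groups forces the C3' silyloxy group axial, where it covers one face of the flattened radical, so the hindered thiol should deliver hydrogen axially from the other face and leave the aryl group equatorial and cis to oxygen, (3S,4R). Ring closure must outrun hydrogen transfer to the open-chain radical, hence high dilution and little thiol, and an arenethiol is chosen because its weak S–H bond makes transfer to the benzylic radical downhill while its bulky thiyl radical adds poorly to the styrene. The α-amino carbons C2' and C6' of 12 are not stereogenic, so reversible oxidation of the product amine cannot erode configuration.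

Step 7
Reactants: 12 the silyloxy piperidine
Product: 14 (3S,4R)-4-(3-acetyl-2-hydroxy-4,6-dimethoxyphenyl)-1-methylpiperidin-3-yl acetate, via piperidinyl acetate 13 (not isolated)
Conditions: Ac2O (10 equiv), BF3·OEt2 (10 equiv), CH2Cl2, 0 °C to 25 °C; aq. Na2CO3
Reagents that add atoms: acetic anhydride, CC(=O)OC(C)=O
Why: In this Friedel–Crafts acetylation the Lewis acid/anhydride pair first exchanges the silyl ether for an acetate (a known direct conversion), then acetylates one of the two equivalent free ring positions, and the boron chelate of the new ketone cleaves the most crowded, out-of-plane ortho-methoxy group (the one between acetyl and piperidinyl), which is the oxygen that must become O1; both stereocentres are spectators.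

Step 8
Reactants: 14 the ortho-hydroxyacetophenone
Product: 16 8-[(3S,4R)-3-hydroxy-1-methylpiperidin-4-yl]-5,7-dimethoxy-2-methyl-4H-chromen-4-one, via 1,3-diketone 15 (not isolated)
Conditions: NaH (6 equiv), EtOAc, reflux; then 6 M aq. HCl, 90 °C; Na2CO3 to pH 9
Reagents that add atoms: ethyl acetate, CCOC(C)=O
Why: Claisen condensation of the methyl ketone enolate with ethyl acetate gives the 1,3-diketone, and hot aqueous acid closes the phenol onto it (cyclodehydration to the 2-methylchromone) and hydrolyses the C3' acetate in the same pot.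

Step 9
Reactants: 16 the dimethoxychromone
Product: 17 5,7-dihydroxy-8-[(3S,4R)-3-hydroxy-1-methylpiperidin-4-yl]-2-methyl-4H-chromen-4-one (rohitukine)
Conditions: pyridine hydrochloride (excess), neat, 180 °C; aq. Na2CO3 to pH 8–9
Reagents that add atoms: none
Why: Aryl methyl ether cleavage by SN2 attack of chloride on the protonated ethers in molten pyridine hydrochloride is well established for 5,7-dimethoxychromones and flavones, and the protonated piperidinol offers no easy path to elimination or epimerisation.

Step 10
Reactants: 17 rohitukine; 18 angelic acid, (Z)-2-methylbut-2-enoic acid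
Product: 20 (3S,4R)-4-{2-methyl-5,7-bis[(Z)-2-methylbut-2-enoyloxy]-4-oxo-4H-chromen-8-yl}-1-methylpiperidin-3-yl (Z)-2-methylbut-2-enoate, via mixed anhydride 19 (not isolated)
Conditions: 18 (6 equiv), 2,4,6-trichlorobenzoyl chloride (6 equiv), Et3N (12 equiv), toluene, 25 °C; then 17, toluene/1,4-dioxane, 80 °C
Reagents that add atoms: 2,4,6-trichlorobenzoyl chloride, O=C(Cl)c1c(Cl)cc(Cl)cc1Cl (aroyl part of 19 only)
Why: A Yamaguchi-type mixed-anhydride esterification run without a nucleophilic pyridine catalyst is the variant known to transfer the angeloyl group with its Z geometry intact, and excess reagent removes any need for site selection, since the phenols are acylated too and bring the substrate into solution while the crowded axial C3' hydroxyl reacts on heating (material still free at O5 converges in step 11).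

Step 11
Reactants: 20 the tris-angelate
Product: 21 (3S,4R)-4-(5,7-dihydroxy-2-methyl-4-oxo-4H-chromen-8-yl)-1-methylpiperidin-3-yl (Z)-2-methylbut-2-enoate (target)
Conditions: K2CO3 (3 equiv), MeOH, 0 °C; pH 7 phosphate buffer
Reagents that add atoms: none
Why: In this chemoselective transesterification the aryl esters of the acidic chromone phenols are far better acyl donors than a hindered secondary alkyl α,β-unsaturated ester, so cold carbonate/methanol should strip O5 and O7 only and leave the C3' angelate, its Z geometry and both stereocentres alone.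

Compound list
1 | sarcosine tert-butyl ester hydrochloride | CNCC(=O)OC(C)(C)C.Cl | starting material
2 | 2-chloro-N-methoxy-N-methylacetamide | CON(C)C(=O)CCl | starting material
3 | tert-butyl N-{2-[methoxy(methyl)amino]-2-oxoethyl}-N-methylglycinate | CON(C)C(=O)CN(C)CC(=O)OC(C)(C)C | intermediate
4 | 2',4',6'-trimethoxyacetophenone | CC(=O)c1c(OC)cc(OC)cc1OC | starting material
5 | N'-[1-(2,4,6-trimethoxyphenyl)ethylidene]-2,4,6-triisopropylbenzenesulfonohydrazide (C=N geometry not defined) | CC(=NNS(=O)(=O)c1c(C(C)C)cc(C(C)C)cc1C(C)C)c2c(OC)cc(OC)cc2OC | intermediate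
6 | [1-(2,4,6-trimethoxyphenyl)vinyl]lithium | [Li]C(=C)c1c(OC)cc(OC)cc1OC | intermediate
7 | tert-butyl N-methyl-N-[2-oxo-3-(2,4,6-trimethoxyphenyl)but-3-en-1-yl]glycinate | CC(C)(C)OC(=O)CN(C)CC(=O)C(=C)c1c(OC)cc(OC)cc1OC | intermediate
8 | tert-butyl N-[(2S)-2-hydroxy-3-(2,4,6-trimethoxyphenyl)but-3-en-1-yl]-N-methylglycinate | CC(C)(C)OC(=O)CN(C)C[C@@H](O)C(=C)c1c(OC)cc(OC)cc1OC | intermediate
9 | tert-butyl N-[(2S)-2-(tert-butyldimethylsilyloxy)-3-(2,4,6-trimethoxyphenyl)but-3-en-1-yl]-N-methylglycinate | CC(C)(C)OC(=O)CN(C)C[C@@H](O[Si](C)(C)C(C)(C)C)C(=C)c1c(OC)cc(OC)cc1OC | intermediate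
10 | tert-butyldimethylsilyl N-[(2S)-2-(tert-butyldimethylsilyloxy)-3-(2,4,6-trimethoxyphenyl)but-3-en-1-yl]-N-methylglycinate | CC(C)(C)[Si](C)(C)OC(=O)CN(C)C[C@@H](O[Si](C)(C)C(C)(C)C)C(=C)c1c(OC)cc(OC)cc1OC | intermediate
11 | N-[(2S)-2-(tert-butyldimethylsilyloxy)-3-(2,4,6-trimethoxyphenyl)but-3-en-1-yl]-N-methylglycine | OC(=O)CN(C)C[C@@H](O[Si](C)(C)C(C)(C)C)C(=C)c1c(OC)cc(OC)cc1OC | intermediate
12 | (3S,4R)-3-(tert-butyldimethylsilyloxy)-1-methyl-4-(2,4,6-trimethoxyphenyl)piperidine | CC(C)(C)[Si](C)(C)O[C@@H]1CN(C)CC[C@@H]1c1c(OC)cc(OC)cc1OC | intermediate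
13 | (3S,4R)-1-methyl-4-(2,4,6-trimethoxyphenyl)piperidin-3-yl acetate | CC(=O)O[C@@H]1CN(C)CC[C@@H]1c1c(OC)cc(OC)cc1OC | intermediate
14 | (3S,4R)-4-(3-acetyl-2-hydroxy-4,6-dimethoxyphenyl)-1-methylpiperidin-3-yl acetate | CC(=O)O[C@@H]1CN(C)CC[C@@H]1c1c(OC)cc(OC)c(C(C)=O)c1O | intermediate
15 | (3S,4R)-4-[2-hydroxy-4,6-dimethoxy-3-(3-oxobutanoyl)phenyl]-1-methylpiperidin-3-yl acetate | CC(=O)O[C@@H]1CN(C)CC[C@@H]1c1c(OC)cc(OC)c(C(=O)CC(C)=O)c1O | intermediate
16 | 8-[(3S,4R)-3-hydroxy-1-methylpiperidin-4-yl]-5,7-dimethoxy-2-methyl-4H-chromen-4-one | O[C@@H]1CN(C)CC[C@@H]1c1c(OC)cc(OC)c2c(=O)cc(C)oc12 | intermediate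
17 | 5,7-dihydroxy-8-[(3S,4R)-3-hydroxy-1-methylpiperidin-4-yl]-2-methyl-4H-chromen-4-one (rohitukine) | O[C@@H]1CN(C)CC[C@@H]1c1c(O)cc(O)c2c(=O)cc(C)oc12 | intermediate
18 | angelic acid, (Z)-2-methylbut-2-enoic acid | C/C=C(/C)C(=O)O | starting material
19 | (Z)-2-methylbut-2-enoic 2,4,6-trichlorobenzoic anhydride | C/C=C(/C)C(=O)OC(=O)c1c(Cl)cc(Cl)cc1Cl | intermediate
20 | (3S,4R)-4-{2-methyl-5,7-bis[(Z)-2-methylbut-2-enoyloxy]-4-oxo-4H-chromen-8-yl}-1-methylpiperidin-3-yl (Z)-2-methylbut-2-enoate | C/C=C(/C)C(=O)O[C@@H]1CN(C)CC[C@@H]1c1c(OC(=O)/C(C)=C\C)cc(OC(=O)/C(C)=C\C)c2c(=O)cc(C)oc12 | intermediate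
21 | (3S,4R)-4-(5,7-dihydroxy-2-methyl-4-oxo-4H-chromen-8-yl)-1-methylpiperidin-3-yl (Z)-2-methylbut-2-enoate | C/C=C(/C)C(=O)O[C@@H]1CN(C)CC[C@@H]1c1c(O)cc(O)c2c(=O)cc(C)oc12 | target

Total step count: 11. Longest linear sequence: 10 steps (4 to 21, steps 2–11); step 1 is the only side branch.

Steps most likely to fail

Risk 1, step 6. A nucleophilic radical meets an electron-rich styrene that is twisted out of conjugation. Ring closure may therefore be slow enough for the thiol to hand hydrogen to the open-chain C6' radical first. Hydrogen delivery to both faces of the C4' radical is the second concern. The fallback sets out from 11 and comes back at 12, and it makes the same C5'–C6' bond by polar means, where the polarity is matched. Activation of the carboxyl group of 11 with POCl3 in CH2Cl2 and loss of CO, the known decarbonylation of α-tertiary-amino acids, gives the (S)-N-methylene iminium chloride F1. The electron-rich styrene attacks F1 in a cationic 6-endo closure of the aza-Prins type. The trimethoxybenzyl cation then loses a C5' proton to give the (S)-3-silyloxy-4-aryl-1,2,3,6-tetrahydropyridine F2. Hydrogenation of F2 (H2, PtO2, EtOAc) should occur on the face away from the pseudoaxial silyloxy group. That places the C4' hydrogen trans to oxygen and gives 12.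

Risk 2, step 10. The activated angeloyl unit may isomerise from Z to E during the long heating that the crowded axial C3' hydroxyl needs, or acylation at that position may stall. The fallback sets out from 17 and comes back at 21, and it builds the Z alkene on the ester instead of transferring it.
- TBSCl (2.4 equiv) and imidazole in DMF silylate the two phenols ahead of the hindered alcohol and give the 5,7-bis-silyl ether F3.
- 2-[Bis(2,2,2-trifluoroethoxy)phosphoryl]propanoic acid, EDC·HCl and DMAP can be pushed as hard as needed, because this acid has no alkene to isomerise, and give the phosphonopropionate F4.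
- A Still–Gennari olefination (KN(SiMe3)2, 18-crown-6, THF, −78 °C, acetaldehyde) should form the Z-trisubstituted enoate, the bis-silylated angelate F5.
- Et3N·3HF in THF at 0 °C removes the phenolic silyl groups and gives 21.

Risk 3, step 4. The substrate nitrogen may tie up the boron of the oxazaborolidine. Uncatalysed background reduction or 1,4-reduction would then erode enantiofacial control. The fallback sets out from 5 (with 2 and 1) and comes back at 8, and it joins the same three building blocks in the other order, so the asymmetric step sees no amine and a truly small arm. Vinyllithium 6, made from 5 as in step 3, is added to 2 to give the α-chloro enone F6. Oxazaborolidine reduction of this α-chloroketone, a classic substrate class for the method, gives the (S)-chlorohydrin F7. K2CO3 in MeCN closes F7 to the (S)-vinyloxirane F8. The free base of 1 opens F8 at its CH2 terminus, and since the C–O bond at the stereocentre is never broken, this gives 8.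

Further compounds
F1 | step 6 | N-[(2S)-2-(tert-butyldimethylsilyloxy)-3-(2,4,6-trimethoxyphenyl)but-3-en-1-yl]-N-methylmethaniminium chloride | C=[N+](C)C[C@@H](O[Si](C)(C)C(C)(C)C)C(=C)c1c(OC)cc(OC)cc1OC.[Cl-]
F2 | step 6 | (3S)-3-(tert-butyldimethylsilyloxy)-1-methyl-4-(2,4,6-trimethoxyphenyl)-1,2,3,6-tetrahydropyridine | CC(C)(C)[Si](C)(C)O[C@@H]1CN(C)CC=C1c1c(OC)cc(OC)cc1OC
F3 | step 10 | 5,7-bis(tert-butyldimethylsilyloxy)-8-[(3S,4R)-3-hydroxy-1-methylpiperidin-4-yl]-2-methyl-4H-chromen-4-one | O[C@@H]1CN(C)CC[C@@H]1c1c(O[Si](C)(C)C(C)(C)C)cc(O[Si](C)(C)C(C)(C)C)c2c(=O)cc(C)oc12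
F4 | step 10 | (3S,4R)-4-[5,7-bis(tert-butyldimethylsilyloxy)-2-methyl-4-oxo-4H-chromen-8-yl]-1-methylpiperidin-3-yl 2-[bis(2,2,2-trifluoroethoxy)phosphoryl]propanoate (both epimers at the phosphonate carbon) | CC(C(=O)O[C@@H]1CN(C)CC[C@@H]1c1c(O[Si](C)(C)C(C)(C)C)cc(O[Si](C)(C)C(C)(C)C)c2c(=O)cc(C)oc12)P(=O)(OCC(F)(F)F)OCC(F)(F)F
F5 | step 10 | (3S,4R)-4-[5,7-bis(tert-butyldimethylsilyloxy)-2-methyl-4-oxo-4H-chromen-8-yl]-1-methylpiperidin-3-yl (Z)-2-methylbut-2-enoate | C/C=C(/C)C(=O)O[C@@H]1CN(C)CC[C@@H]1c1c(O[Si](C)(C)C(C)(C)C)cc(O[Si](C)(C)C(C)(C)C)c2c(=O)cc(C)oc12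
F6 | step 4 | 1-chloro-3-(2,4,6-trimethoxyphenyl)but-3-en-2-one | ClCC(=O)C(=C)c1c(OC)cc(OC)cc1OC
F7 | step 4 | (2S)-1-chloro-3-(2,4,6-trimethoxyphenyl)but-3-en-2-ol | ClC[C@@H](O)C(=C)c1c(OC)cc(OC)cc1OC
F8 | step 4 | (2S)-2-[1-(2,4,6-trimethoxyphenyl)vinyl]oxirane | C1O[C@H]1C(=C)c2c(OC)cc(OC)cc2OC
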